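**Assumption:** siphulin has no stereocentre, so the SMILES defines one achiral compound and no stereocontrol is needed; 5-heptylresorcinol and methyl 3,5-dihydroxyphenylacetate are taken as catalogue chemicals.

## Retrosynthetic overview

- Both benzene rings are bought: 5-heptylresorcinol (1) is C-acetylated (via ketiminium salt 2) to the o-hydroxyacetophenone 3; methyl 3,5-dihydroxyphenylacetate (4) is formylated (via iminium salt 5) to aldehyde 6 and oxidised to the half-ester acid 7.
- Key disconnection: the O1–C2 bond of the γ-pyrone (C–O); cyclodehydration of the o-hydroxyaryl β-diketone acid 8 gives siphulin (9).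
- 8 is disconnected at C2–C3 into 3 and 7 (crossed Claisen), run without protecting groups in the same flask as the ring closure.
- Ring order: the pyranone is the only ring made and is closed last.

## Route

Step 1
Reactants: 1 5-heptylbenzene-1,3-diol
Product: 3 1-(2-heptyl-4,6-dihydroxyphenyl)ethan-1-one, via ketiminium chloride 2 (not isolated)
Conditions: MeCN, ZnCl2 (cat.), HCl (g), Et2O, 0 °C; then H2O, reflux
Reagents that add atoms: acetonitrile, CC#N; water, O
Why: Houben–Hoesch acylation, in which the ZnCl2/HCl-activated nitrile attacks the most nucleophilic position of the 5-alkylresorcinol (para to one OH, ortho to the other, next to the heptyl chain) and the ketiminium salt is hydrolysed to the hydrogen-bonded o-hydroxyacetophenone; no stereocentre is formed.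

Step 2
Reactants: 4 methyl 2-(3,5-dihydroxyphenyl)acetate
Product: 6 methyl 2-(2-formyl-3,5-dihydroxyphenyl)acetate, via aryl iminium chloride 5 (not isolated)
Conditions: POCl3, DMF, MeCN, 0 °C → rt; then H2O, 50 °C
Reagents that add atoms: N,N-dimethylformamide, CN(C)C=O; water, O
Why: Vilsmeier–Haack formylation, in which the chloroiminium ion reacts at the two equivalent positions next to the CH2CO2Me arm (each para to one OH) rather than at the hindered position between the hydroxyls, and hydrolysis of the iminium salt releases the aldehyde with the methyl ester untouched.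

Step 3
Reactants: 6 methyl 2-(2-formyl-3,5-dihydroxyphenyl)acetate
Product: 7 2,4-dihydroxy-6-(2-methoxy-2-oxoethyl)benzoic acid
Conditions: NaClO2, NaH2PO4, DMSO/H2O, 0 °C → rt
Reagents that add atoms: sodium chlorite, [Na+].[O-]Cl=O
Why: Pinnick (Lindgren) oxidation, in which chlorous acid converts the aldehyde to the carboxylic acid at about pH 4 while DMSO scavenges the HOCl that would otherwise chlorinate the resorcinol ring, leaving the aliphatic methyl ester intact and the aromatic carboxyl free.

Step 4
Reactants: 3 1-(2-heptyl-4,6-dihydroxyphenyl)ethan-1-one; 7 2,4-dihydroxy-6-(2-methoxy-2-oxoethyl)benzoic acid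
Product: 9 siphulin, via diketone acid 8 (not isolated)
Conditions: 3 (2 equiv), LDA (9 equiv), THF–DMPU, −78 → 45 °C; then 3 M aq. HCl/AcOH, 25–40 °C
Reagents that add atoms: none
Why: Proposed new method: a protecting-group-free crossed Claisen/cyclodehydration in which both partners are lithium polyanions, not shown for an ester electrophile that carries two free phenols and a free carboxylic acid; the enolate of trilithiated 3 adds to the aliphatic methyl ester of trilithiated 7, whose carboxylate cannot be attacked (no Dieckmann-type naphthol formation) and whose charge disfavours α-deprotonation and self-condensation, the tetrahedral intermediate loses methoxide to give the diketonate as thermodynamic sink (the second equivalent of 3 takes up its proton), and acidification lets the chelated 2-OH of 8 add to the distal ketone (6-exo-trig hemiketal) and lose water to form the O1–C2 bond of the γ-pyrone while the benzoic acid stays free; the closest known reaction type is the lithium amide polyanion C-acylation of unprotected polyhydroxyacetophenones with aroyl chlorides followed by acid cyclodehydration (Claisen/cyclodehydration chromone synthesis).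

## Compound list

1 | 5-heptylbenzene-1,3-diol (5-heptylresorcinol) | CCCCCCCc1cc(O)cc(O)c1 | starting material
2 | 1-(2-heptyl-4,6-dihydroxyphenyl)ethan-1-iminium chloride (ketiminium chloride) | CCCCCCCc1cc(O)cc(O)c1C(C)=[NH2+].[Cl-] | intermediate
3 | 1-(2-heptyl-4,6-dihydroxyphenyl)ethan-1-one | CCCCCCCc1cc(O)cc(O)c1C(C)=O | intermediate
4 | methyl 2-(3,5-dihydroxyphenyl)acetate | COC(=O)Cc1cc(O)cc(O)c1 | starting material
5 | N-{[2,4-dihydroxy-6-(2-methoxy-2-oxoethyl)phenyl]methylidene}-N-methylmethanaminium chloride (aryl iminium chloride) | COC(=O)Cc1cc(O)cc(O)c1C=[N+](C)C.[Cl-] | intermediate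
6 | methyl 2-(2-formyl-3,5-dihydroxyphenyl)acetate | COC(=O)Cc1cc(O)cc(O)c1C=O | intermediate
7 | 2,4-dihydroxy-6-(2-methoxy-2-oxoethyl)benzoic acid | COC(=O)Cc1cc(O)cc(O)c1C(=O)O | intermediate
8 | 2-[4-(2-heptyl-4,6-dihydroxyphenyl)-2,4-dioxobutyl]-4,6-dihydroxybenzoic acid (diketone acid) | CCCCCCCc1cc(O)cc(O)c1C(=O)CC(=O)Cc1cc(O)cc(O)c1C(=O)O | intermediate
9 | siphulin, 2-[(5-heptyl-7-hydroxy-4-oxo-4H-chromen-2-yl)methyl]-4,6-dihydroxybenzoic acid | CCCCCCCc1cc(O)cc2oc(Cc3cc(O)cc(O)c3C(=O)O)cc(=O)c12 | target

## Step count and risks

Total steps: 4. Longest linear sequence: 3 steps (4 → 6 → 7 → 9); the branch 1 → 3 is one step.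

**Step 4 (the proposed new step).** The hexalithiated mixture may be too aggregated or insoluble to react, the arylacetate CH2 of 7 may be deprotonated instead of its ester being attacked, and the acid stage could cause some decarboxylation of the β-resorcylic acid. The fallback uses known chemistry (silyl protection, standard dianion Claisen, acidic desilylation/cyclodehydration); it sets out from 3 and 7 and comes back at 9. Compound 3 is silylated at its non-chelated 4-OH (TBSCl, imidazole, DMF) to 1-[4-(tert-butyldimethylsilyloxy)-2-heptyl-6-hydroxyphenyl]ethan-1-one F1. Compound 7 is persilylated (excess TBSCl, imidazole, DMF) to tert-butyldimethylsilyl 2,4-bis(tert-butyldimethylsilyloxy)-6-(2-methoxy-2-oxoethyl)benzoate F2. The dianion of F1 (LiHMDS, THF, −78 °C → rt) is condensed with the aliphatic methyl ester of F2 to tert-butyldimethylsilyl 2-{4-[4-(tert-butyldimethylsilyloxy)-2-heptyl-6-hydroxyphenyl]-2,4-dioxobutyl}-4,6-bis(tert-butyldimethylsilyloxy)benzoate F3. Aqueous HCl in MeOH/THF at 40 °C then removes all four silyl groups from F3 and cyclodehydrates it to 9.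

**Step 1.** The Hoesch acylation can also attack the position between the two hydroxyls or acylate twice, and the regioisomers are hard to separate. The fallback changes the approach to a formylation, which is more regioselective on 5-alkylresorcinols, followed by a one-carbon addition and oxidation; it sets out from 1 and comes back at 3. Vilsmeier–Haack reaction of 1 (POCl3, DMF) gives N-[(2-heptyl-4,6-dihydroxyphenyl)methylidene]-N-methylmethanaminium chloride F4, which is hydrolysed in the work-up to 2-heptyl-4,6-dihydroxybenzaldehyde F5. Excess MeMgBr (THF, 0 °C; the two phenoxides are tolerated) converts F5 to racemic 5-heptyl-4-(1-hydroxyethyl)benzene-1,3-diol F6. F6 is used crude, and activated MnO2 oxidises its benzylic alcohol to 3.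

**Step 3.** The free resorcinol ring may be chlorinated or over-oxidised by HOCl despite the scavenger. The fallback masks the phenols before the oxidation; it sets out from 6 and comes back at 7. Ac2O/pyridine converts 6 to methyl 2-(3,5-diacetoxy-2-formylphenyl)acetate F7. Standard Pinnick oxidation of the now electron-poor aldehyde gives 2,4-diacetoxy-6-(2-methoxy-2-oxoethyl)benzoic acid F8. K2CO3 in MeOH at 0 °C cleaves the two aryl acetates of F8, leaving the methyl ester as it is, to give 7.

## Further compounds

F1 | step 4 | 1-[4-(tert-butyldimethylsilyloxy)-2-heptyl-6-hydroxyphenyl]ethan-1-one | CCCCCCCc1cc(O[Si](C)(C)C(C)(C)C)cc(O)c1C(C)=O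
F2 | step 4 | tert-butyldimethylsilyl 2,4-bis(tert-butyldimethylsilyloxy)-6-(2-methoxy-2-oxoethyl)benzoate | COC(=O)Cc1cc(O[Si](C)(C)C(C)(C)C)cc(O[Si](C)(C)C(C)(C)C)c1C(=O)O[Si](C)(C)C(C)(C)C
F3 | step 4 | tert-butyldimethylsilyl 2-{4-[4-(tert-butyldimethylsilyloxy)-2-heptyl-6-hydroxyphenyl]-2,4-dioxobutyl}-4,6-bis(tert-butyldimethylsilyloxy)benzoate | CCCCCCCc1cc(O[Si](C)(C)C(C)(C)C)cc(O)c1C(=O)CC(=O)Cc1cc(O[Si](C)(C)C(C)(C)C)cc(O[Si](C)(C)C(C)(C)C)c1C(=O)O[Si](C)(C)C(C)(C)C
F4 | step 1 | N-[(2-heptyl-4,6-dihydroxyphenyl)methylidene]-N-methylmethanaminium chloride | CCCCCCCc1cc(O)cc(O)c1C=[N+](C)C.[Cl-]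
F5 | step 1 | 2-heptyl-4,6-dihydroxybenzaldehyde | CCCCCCCc1cc(O)cc(O)c1C=O
F6 | step 1 | 5-heptyl-4-(1-hydroxyethyl)benzene-1,3-diol (racemic) | CCCCCCCc1cc(O)cc(O)c1C(C)O
F7 | step 3 | methyl 2-(3,5-diacetoxy-2-formylphenyl)acetate | COC(=O)Cc1cc(OC(C)=O)cc(OC(C)=O)c1C=O
F8 | step 3 | 2,4-diacetoxy-6-(2-methoxy-2-oxoethyl)benzoic acid | COC(=O)Cc1cc(OC(C)=O)cc(OC(C)=O)c1C(=O)O
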